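**Retrosynthetic overview**

1. Target 31 ⇐ hydroxy acid 28 (angeloylation last) ⇐ nitrile 26 (C19 carried as C≡N) ⇐ 5,7-diene 25 by ionic 1,2-hydrogenation, which sets 5α-H and leaves C7=C8.
2. Key disconnection: rings A and B are formed together from the monocyclic pyranone 20 by one intramolecular [4+2] cycloaddition with loss of CO2; the new bonds are C8–C9 (ring B) and C5–C10 (ring A).
3. Enabling feature: C5–C6–C7–C8 of ring B, with the C17 methyl on C8, is the diene of a 3-methyl-2H-pyran-2-one; C9–C10 with C11 and C20 cis is an (E)-trisubstituted alkene; C4 and C1–C3 of ring A are the four-atom tether.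
4. 20 ⇐ B-alkyl Suzuki–Miyaura coupling (C1–C10) of pyranone nitrile 18 with vinyl iodide 9. C4 in 18 comes from enantioselective allylation of ethyl 2-cyanopropanoate and the pyranone from a β-keto ester dianion; 9 comes from nerol, which supplies the (13Z)-alkene.
5. Ring order: the sacrificial pyranone first, then rings A and B together in step 12; no ring is formed afterwards.

Key step: step 12

Remark: in step 6 the antipode of the PhTRAP ligand that delivers (R)-11 is used; which antipode this is must be checked on the first run.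

**Step 1**
Reactants: 1 nerol, (2Z)-3,7-dimethylocta-2,6-dien-1-ol
Product: 2 neryl tert-butyldiphenylsilyl ether
Conditions: t-BuPh2SiCl, imidazole, CH2Cl2, 0 °C → rt
Reagents that add atoms: tert-butyl(chloro)diphenylsilane, CC(C)(C)[Si](Cl)(c1ccccc1)c1ccccc1
Why: Standard O-silylation of a primary allylic alcohol; the (Z)-alkene that becomes C13=C14 comes with nerol and is not touched.

**Step 2**
Reactants: 2 neryl tert-butyldiphenylsilyl ether
Product: 4 (4Z)-6-(tert-butyldiphenylsilyloxy)-4-methylhex-4-enal, via epoxide 3 (not isolated)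
Conditions: mCPBA, CH2Cl2, −20 °C; then H5IO6, THF–H2O, 0 °C
Reagents that add atoms: 3-chloroperoxybenzoic acid, OOC(=O)c1cccc(Cl)c1
Why: Peracid epoxidation should pick the more electron-rich terminal alkene (the other is deactivated by its allylic oxygen), and periodic acid cleaves the epoxide (hydrolysis then glycol cleavage) to the aldehyde carbon C9 and acetone.

**Step 3**
Reactants: 4 (4Z)-6-(tert-butyldiphenylsilyloxy)-4-methylhex-4-enal
Product: 5 tert-butyl[(2Z)-7,7-dibromo-3-methylhepta-2,6-dienyloxy]diphenylsilane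
Conditions: CBr4, PPh3, 2,6-lutidine, CH2Cl2, 0 °C
Reagents that add atoms: carbon tetrabromide, BrC(Br)(Br)Br
Why: First half of the Corey–Fuchs sequence (Wittig-type dibromo-olefination); the new carbon becomes C10.

**Step 4**
Reactants: 5 tert-butyl[(2Z)-7,7-dibromo-3-methylhepta-2,6-dienyloxy]diphenylsilane
Product: 7 tert-butyl[(2Z)-3-methyloct-2-en-6-ynyloxy]diphenylsilane, via lithium acetylide 6 (not isolated)
Conditions: n-BuLi (2.1 equiv), THF, −78 → 0 °C; then MeI, −78 °C → rt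
Reagents that add atoms: iodomethane, CI
Why: Second half of the Corey–Fuchs sequence (Br/Li exchange, 1,2-shift, deprotonation) followed by C-methylation of the acetylide; the methyl becomes C20.

**Step 5**
Reactants: 7 tert-butyl[(2Z)-3-methyloct-2-en-6-ynyloxy]diphenylsilane
Product: 9 tert-butyl[(2Z,6E)-7-iodo-3-methylocta-2,6-dienyloxy]diphenylsilane, via alkenylzirconocene chloride 8 (not isolated)
Conditions: Cp2Zr(H)Cl (2.5 equiv), THF, 50 °C; then I2, 0 °C
Reagents that add atoms: iodine, II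
Why: syn-Hydrozirconation of the internal alkyne with excess Cp2Zr(H)Cl should equilibrate zirconium to the methyl-bearing carbon, and iodinolysis with retention gives the (E)-2-iodoalkene; this geometry later fixes C11 and C20 cis.

**Step 6**
Reactants: 10 ethyl 2-cyanopropanoate (racemic)
Product: 11 ethyl (2R)-2-cyano-2-methylpent-4-enoate
Conditions: allyl methyl carbonate, Rh(acac)(CO)2 (1 mol %), Pd(C3H5)(C5H5) (1 mol %), PhTRAP (2 mol %), THF, −40 °C
Reagents that add atoms: allyl methyl carbonate, C=CCOC(=O)OC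
Why: Enantioselective allylic alkylation of an α-cyano ester under rhodium/palladium dual catalysis (a chiral rhodium-bound cyano enolate attacks the allylpalladium cation); this sets the quaternary carbon C4, and the allyl group supplies C3, C2 and C1.

**Step 7**
Reactants: 11 ethyl (2R)-2-cyano-2-methylpent-4-enoate
Product: 12 (2R)-2-cyano-2-methylpent-4-enoic acid
Conditions: LiOH, THF–H2O, 0 °C; then 1 M HCl
Reagents that add atoms: lithium hydroxide, [Li+].[OH-]
Why: Saponification of an ester activated by the α-cyano group; the quaternary centre cannot epimerise.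

**Step 8**
Reactants: 12 (2R)-2-cyano-2-methylpent-4-enoic acid; 13 ethyl 2-methyl-3-oxobutanoate
Product: 16 (2R)-2-(4-hydroxy-3-methyl-2-oxo-2H-pyran-6-yl)-2-methylpent-4-enenitrile, via acyl imidazole 14 (not isolated), via diketo ester 15 (not isolated)
Conditions: 1,1'-carbonyldiimidazole, THF, rt; add to the dianion of 13 (NaH then n-BuLi, THF, 0 °C) at −78 °C; 1 M HCl; then DBU, toluene, 80 °C
Reagents that add atoms: none
Why: γ-Acylation of a β-keto ester dianion by an acyl imidazole (Claisen-type) and base-induced lactonisation of the 3,5-diketo ester give the 4-hydroxy-2-pyranone; its ring carbons become C5–C8 and its methyl C17.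

**Step 9**
Reactants: 16 (2R)-2-(4-hydroxy-3-methyl-2-oxo-2H-pyran-6-yl)-2-methylpent-4-enenitrile
Product: 17 6-[(2R)-2-cyanopent-4-en-2-yl]-3-methyl-2-oxo-2H-pyran-4-yl trifluoromethanesulfonate
Conditions: Tf2O, pyridine, CH2Cl2, −78 → 0 °C
Reagents that add atoms: trifluoromethanesulfonic anhydride, O=S(=O)(OS(=O)(=O)C(F)(F)F)C(F)(F)F
Why: O-Sulfonylation of the acidic pyranone hydroxyl.

**Step 10**
Reactants: 17 6-[(2R)-2-cyanopent-4-en-2-yl]-3-methyl-2-oxo-2H-pyran-4-yl trifluoromethanesulfonate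
Product: 18 (2R)-2-methyl-2-(3-methyl-2-oxo-2H-pyran-6-yl)pent-4-enenitrile
Conditions: Pd(OAc)2 (3 mol %), dppf (6 mol %), HCO2H, Et3N, DMF, 50 °C
Reagents that add atoms: none
Why: Palladium-catalysed formate reduction of a vinylogous acyl triflate (oxidative addition, decarboxylation of formate, reductive elimination) removes the superfluous oxygen on the future C7.

**Step 11**
Reactants: 18 (2R)-2-methyl-2-(3-methyl-2-oxo-2H-pyran-6-yl)pent-4-enenitrile; 9 tert-butyl[(2Z,6E)-7-iodo-3-methylocta-2,6-dienyloxy]diphenylsilane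
Product: 20 (2R,6E,10Z)-12-(tert-butyldiphenylsilyloxy)-2,6,10-trimethyl-2-(3-methyl-2-oxo-2H-pyran-6-yl)dodeca-6,10-dienenitrile, via alkylborane 19 (not isolated)
Conditions: 9-BBN, THF, 0 °C → rt; then 9, Pd(dppf)Cl2 (5 mol %), AsPh3, aq. K3PO4, DMF, rt
Reagents that add atoms: none
Why: B-alkyl Suzuki–Miyaura coupling: anti-Markovnikov hydroboration of the allyl group and sp3–sp2 coupling with retention of the (E)-iodoalkene geometry form C1–C10.

**Step 12**
Reactants: 20 (2R,6E,10Z)-12-(tert-butyldiphenylsilyloxy)-2,6,10-trimethyl-2-(3-methyl-2-oxo-2H-pyran-6-yl)dodeca-6,10-dienenitrile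
Product: 22 (1S,4aR,5S)-5-[(3Z)-5-(tert-butyldiphenylsilyloxy)-3-methylpent-3-enyl]-1,4a,6-trimethyl-1,2,3,4,4a,5-hexahydronaphthalene-1-carbonitrile, via bridged lactone 21 (not isolated)
Conditions: o-dichlorobenzene (0.01 M, degassed), BHT, 200 °C, sealed tube
Reagents that add atoms: none
Why: Thermal inverse-electron-demand [4+2] cycloaddition between the pyranone diene (C5=C6–C7=C8) and the tethered electron-rich (E)-alkene C9=C10 gives bridged lactone 21, which loses CO2 by retro-[4+2] at this temperature, so the cycloaddition becomes irreversible; the closest known reaction type is the intramolecular Diels–Alder reaction of 2-pyranones with unactivated alkenes followed by CO2 extrusion. Ring A closes through the C5–C10 bond over the four-atom tether C4–C3–C2–C1 and ring B through the C8–C9 bond, both as the two σ-bonds of one suprafacial cycloaddition. The C9/C10 relationship (C11 and C20 cis) follows from the (E)-alkene geometry. The sense relative to C4 should follow from the chair-like tether, in which the slender nitrile rather than the methyl group takes the axial position that is 1,3-diaxial to the incoming C20 methyl, so that C19 and C20 end up cis. The step needs π-facial selectivity relative to C4 and chemoselectivity for C9=C10 over the remote C13=C14 alkene; the small nitrile and the ring size (six- against ten-membered closure) should secure both. The bridgehead centres C5 and C8 of 21 are erased on CO2 loss, so both tether orientations converge on 22.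

**Step 13**
Reactants: 22 (1S,4aR,5S)-5-[(3Z)-5-(tert-butyldiphenylsilyloxy)-3-methylpent-3-enyl]-1,4a,6-trimethyl-1,2,3,4,4a,5-hexahydronaphthalene-1-carbonitrile
Product: 23 (1S,4aR,5S)-5-[(3Z)-5-hydroxy-3-methylpent-3-enyl]-1,4a,6-trimethyl-1,2,3,4,4a,5-hexahydronaphthalene-1-carbonitrile
Conditions: Bu4NF, THF, 0 °C → rt
Reagents that add atoms: none
Why: Fluoride cleavage of the silyl ether; nothing else in the molecule is fluoride- or base-labile.

**Step 14**
Reactants: 23 (1S,4aR,5S)-5-[(3Z)-5-hydroxy-3-methylpent-3-enyl]-1,4a,6-trimethyl-1,2,3,4,4a,5-hexahydronaphthalene-1-carbonitrile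
Product: 24 (1S,4aR,5S)-1,4a,6-trimethyl-5-[(3Z)-3-methyl-5-oxopent-3-enyl]-1,2,3,4,4a,5-hexahydronaphthalene-1-carbonitrile
Conditions: MnO2, CH2Cl2, rt
Reagents that add atoms: none
Why: Neutral MnO2 oxidation of an allylic alcohol, which should keep the (Z)-geometry of the enal.

**Step 15**
Reactants: 24 (1S,4aR,5S)-1,4a,6-trimethyl-5-[(3Z)-3-methyl-5-oxopent-3-enyl]-1,2,3,4,4a,5-hexahydronaphthalene-1-carbonitrile
Product: 25 (2Z)-5-[(1S,5S,8aR)-5-cyano-2,5,8a-trimethyl-1,5,6,7,8,8a-hexahydronaphthalen-1-yl]-3-methylpent-2-enoic acid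
Conditions: NaClO2, NaH2PO4, 2-methylbut-2-ene, t-BuOH–H2O, 0 °C
Reagents that add atoms: sodium chlorite, [Na+].[O-]Cl=O
Why: Pinnick oxidation; the alkene scavenger protects the ring diene from HOCl, and the conjugated acid makes the side-chain alkene inert to the acid of step 16.

**Step 16**
Reactants: 25 (2Z)-5-[(1S,5S,8aR)-5-cyano-2,5,8a-trimethyl-1,5,6,7,8,8a-hexahydronaphthalen-1-yl]-3-methylpent-2-enoic acid
Product: 26 (2Z)-5-[(1S,4aR,5S,8aR)-5-cyano-2,5,8a-trimethyl-1,4,4a,5,6,7,8,8a-octahydronaphthalen-1-yl]-3-methylpent-2-enoic acid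
Conditions: CF3CO2H (10 equiv), Et3SiH (1.2 equiv), CH2Cl2, −20 → 0 °C
Reagents that add atoms: none
Why: Ionic hydrogenation (acid/hydrosilane) of a conjugated diene: axial protonation of C5 from the α-face (the β-face is screened by the axial nitrile and C20) gives the allyl cation C6–C7–C8, which keeps the charge away from the nitrile, and hydride transfer to the less hindered terminus C6 should leave C7=C8 and set 5α-H (trans ring fusion).

**Step 17**
Reactants: 26 (2Z)-5-[(1S,4aR,5S,8aR)-5-cyano-2,5,8a-trimethyl-1,4,4a,5,6,7,8,8a-octahydronaphthalen-1-yl]-3-methylpent-2-enoic acid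
Product: 28 (2Z)-5-[(1S,4aR,5S,8aR)-5-(hydroxymethyl)-2,5,8a-trimethyl-1,4,4a,5,6,7,8,8a-octahydronaphthalen-1-yl]-3-methylpent-2-enoic acid, via aldehyde 27 (not isolated)
Conditions: i-Bu2AlH (3.5 equiv), CH2Cl2, −78 → −40 °C; 1 M HCl; then NaBH4, MeOH, 0 °C
Reagents that add atoms: water, O
Why: i-Bu2AlH adds once to the hindered nitrile while the acid is tied up as its aluminium carboxylate; hydrolysis gives aldehyde 27, which NaBH4 reduces, and no stereocentre is touched because C4 is quaternary.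

**Step 18**
Reactants: 28 (2Z)-5-[(1S,4aR,5S,8aR)-5-(hydroxymethyl)-2,5,8a-trimethyl-1,4,4a,5,6,7,8,8a-octahydronaphthalen-1-yl]-3-methylpent-2-enoic acid; 29 angelic acid, (2Z)-2-methylbut-2-enoic acid
Product: 31 (2Z)-3-methyl-5-[(1S,4aR,5S,8aR)-2,5,8a-trimethyl-5-{[(2Z)-2-methylbut-2-enoyl]oxymethyl}-1,4,4a,5,6,7,8,8a-octahydronaphthalen-1-yl]pent-2-enoic acid, via mixed anhydride 30 (not isolated)
Conditions: 29, 2,4,6-trichlorobenzoyl chloride, Et3N, toluene, rt; then 28, toluene, 75 °C; aq. NaHCO3–THF work-up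
Reagents that add atoms: none
Why: Yamaguchi-type mixed-anhydride acylation without a nucleophilic catalyst should keep the (Z)-geometry of the angeloyl group; the neopentyl C19 hydroxyl is the only alcohol, and anhydrides formed at the C15 carboxylate are cleaved again in the aqueous work-up.

**Compound list**

1 | nerol, (2Z)-3,7-dimethylocta-2,6-dien-1-ol | CC(C)=CCC/C(C)=C\CO | starting material
2 | neryl tert-butyldiphenylsilyl ether | CC(C)=CCC/C(C)=C\CO[Si](c1ccccc1)(c1ccccc1)C(C)(C)C | intermediate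
3 | 6,7-epoxide of 2 (racemic at the epoxide) | CC1(C)OC1CC/C(C)=C\CO[Si](c2ccccc2)(c2ccccc2)C(C)(C)C | intermediate
4 | (4Z)-6-(tert-butyldiphenylsilyloxy)-4-methylhex-4-enal | O=CCC/C(C)=C\CO[Si](c1ccccc1)(c1ccccc1)C(C)(C)C | intermediate
5 | tert-butyl[(2Z)-7,7-dibromo-3-methylhepta-2,6-dienyloxy]diphenylsilane | BrC(Br)=CCC/C(C)=C\CO[Si](c1ccccc1)(c1ccccc1)C(C)(C)C | intermediate
6 | lithium acetylide of 7 | [Li]C#CCC/C(C)=C\CO[Si](c1ccccc1)(c1ccccc1)C(C)(C)C | intermediate
7 | tert-butyl[(2Z)-3-methyloct-2-en-6-ynyloxy]diphenylsilane | CC#CCC/C(C)=C\CO[Si](c1ccccc1)(c1ccccc1)C(C)(C)C | intermediate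
8 | (E)-alkenylzirconocene chloride | C/C(=C\CC/C(C)=C\CO[Si](c1ccccc1)(c1ccccc1)C(C)(C)C)[Zr](Cl)(C1C=CC=C1)C1C=CC=C1 | intermediate
9 | tert-butyl[(2Z,6E)-7-iodo-3-methylocta-2,6-dienyloxy]diphenylsilane | C/C(I)=C\CC/C(C)=C\CO[Si](c1ccccc1)(c1ccccc1)C(C)(C)C | intermediate
10 | ethyl 2-cyanopropanoate (racemic) | CCOC(=O)C(C)C#N | starting material
11 | ethyl (2R)-2-cyano-2-methylpent-4-enoate | N#C[C@@](C(=O)OCC)(C)CC=C | intermediate
12 | (2R)-2-cyano-2-methylpent-4-enoic acid | N#C[C@@](C(=O)O)(C)CC=C | intermediate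
13 | ethyl 2-methyl-3-oxobutanoate | CCOC(=O)C(C)C(C)=O | starting material
14 | (2R)-2-(imidazole-1-carbonyl)-2-methylpent-4-enenitrile | N#C[C@@](C(=O)n1ccnc1)(C)CC=C | intermediate
15 | ethyl (6R)-6-cyano-2,6-dimethyl-3,5-dioxonon-8-enoate (C2 epimers and enol forms) | N#C[C@@](C(=O)CC(=O)C(C)C(=O)OCC)(C)CC=C | intermediate
16 | (2R)-2-(4-hydroxy-3-methyl-2-oxo-2H-pyran-6-yl)-2-methylpent-4-enenitrile | N#C[C@@](c1cc(O)c(C)c(=O)o1)(C)CC=C | intermediate
17 | 6-[(2R)-2-cyanopent-4-en-2-yl]-3-methyl-2-oxo-2H-pyran-4-yl trifluoromethanesulfonate | N#C[C@@](c1cc(OS(=O)(=O)C(F)(F)F)c(C)c(=O)o1)(C)CC=C | intermediate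
18 | (2R)-2-methyl-2-(3-methyl-2-oxo-2H-pyran-6-yl)pent-4-enenitrile | N#C[C@@](c1ccc(C)c(=O)o1)(C)CC=C | intermediate
19 | B-alkyl-9-borabicyclo[3.3.1]nonane from 18 | N#C[C@@](c1ccc(C)c(=O)o1)(C)CCCB1C2CCCC1CCC2 | intermediate
20 | (2R,6E,10Z)-12-(tert-butyldiphenylsilyloxy)-2,6,10-trimethyl-2-(3-methyl-2-oxo-2H-pyran-6-yl)dodeca-6,10-dienenitrile | N#C[C@@](c1ccc(C)c(=O)o1)(C)CCC/C(C)=C/CC/C(C)=C\CO[Si](c2ccccc2)(c2ccccc2)C(C)(C)C | intermediate
21 | bridged lactone, the 2-oxabicyclo[2.2.2]oct-5-en-3-one cycloadduct (both tether orientations at the bridgeheads) | N#C[C@@]1(C)CCC[C@]2(C)[C@@H](CC/C(C)=C\CO[Si](c4ccccc4)(c4ccccc4)C(C)(C)C)C3(C)C=CC12OC3=O | intermediate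
22 | (1S,4aR,5S)-5-[(3Z)-5-(tert-butyldiphenylsilyloxy)-3-methylpent-3-enyl]-1,4a,6-trimethyl-1,2,3,4,4a,5-hexahydronaphthalene-1-carbonitrile | N#C[C@@]1(C)CCC[C@]2(C)[C@@H](CC/C(C)=C\CO[Si](c3ccccc3)(c3ccccc3)C(C)(C)C)C(C)=CC=C12 | intermediate
23 | (1S,4aR,5S)-5-[(3Z)-5-hydroxy-3-methylpent-3-enyl]-1,4a,6-trimethyl-1,2,3,4,4a,5-hexahydronaphthalene-1-carbonitrile | N#C[C@@]1(C)CCC[C@]2(C)[C@@H](CC/C(C)=C\CO)C(C)=CC=C12 | intermediate
24 | (1S,4aR,5S)-1,4a,6-trimethyl-5-[(3Z)-3-methyl-5-oxopent-3-enyl]-1,2,3,4,4a,5-hexahydronaphthalene-1-carbonitrile | N#C[C@@]1(C)CCC[C@]2(C)[C@@H](CC/C(C)=C\C=O)C(C)=CC=C12 | intermediate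
25 | (2Z)-5-[(1S,5S,8aR)-5-cyano-2,5,8a-trimethyl-1,5,6,7,8,8a-hexahydronaphthalen-1-yl]-3-methylpent-2-enoic acid | N#C[C@@]1(C)CCC[C@]2(C)[C@@H](CC/C(C)=C\C(=O)O)C(C)=CC=C12 | intermediate
26 | (2Z)-5-[(1S,4aR,5S,8aR)-5-cyano-2,5,8a-trimethyl-1,4,4a,5,6,7,8,8a-octahydronaphthalen-1-yl]-3-methylpent-2-enoic acid | N#C[C@@]1(C)CCC[C@]2(C)[C@@H](CC/C(C)=C\C(=O)O)C(C)=CC[C@@H]12 | intermediate
27 | (2Z)-5-[(1S,4aR,5S,8aR)-5-formyl-2,5,8a-trimethyl-1,4,4a,5,6,7,8,8a-octahydronaphthalen-1-yl]-3-methylpent-2-enoic acid | O=C[C@@]1(C)CCC[C@]2(C)[C@@H](CC/C(C)=C\C(=O)O)C(C)=CC[C@@H]12 | intermediate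
28 | (2Z)-5-[(1S,4aR,5S,8aR)-5-(hydroxymethyl)-2,5,8a-trimethyl-1,4,4a,5,6,7,8,8a-octahydronaphthalen-1-yl]-3-methylpent-2-enoic acid | OC[C@@]1(C)CCC[C@]2(C)[C@@H](CC/C(C)=C\C(=O)O)C(C)=CC[C@@H]12 | intermediate
29 | angelic acid, (2Z)-2-methylbut-2-enoic acid | C/C=C(/C)C(=O)O | starting material
30 | angelic 2,4,6-trichlorobenzoic anhydride | C/C=C(/C)C(=O)OC(=O)c1c(Cl)cc(Cl)cc1Cl | intermediate
31 | (2Z)-3-methyl-5-[(1S,4aR,5S,8aR)-2,5,8a-trimethyl-5-{[(2Z)-2-methylbut-2-enoyl]oxymethyl}-1,4,4a,5,6,7,8,8a-octahydronaphthalen-1-yl]pent-2-enoic acid | C/C=C(/C)C(=O)OC[C@@]1(C)CCC[C@]2(C)[C@@H](CC/C(C)=C\C(=O)O)C(C)=CC[C@@H]12 | target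

**Step count and risks**

Total step count: 18. Longest linear sequence: 13 steps (steps 1–5 then 11–18; the branch 6–10 then 11–18 is equally long).

Steps most likely to fail:

Step 12. The cycloaddition joins two hindered termini, so thermal decomposition may outrun it, and at 200 °C some addition to the other π-face (methyl instead of nitrile axial) may leak through. Fallback: an activated diene that reacts at lower temperature. It sets out from 16: hydroboration with 9-BBN and B-alkyl Suzuki–Miyaura coupling with 9 (conditions of step 11, extra borane for the acidic hydroxyl) would give the hydroxypyranone F1; Tf2O/pyridine would give the pyranonyl triflate F2, whose sulfonate lowers the diene LUMO so that the inverse-demand cycloaddition and CO2 loss should run in toluene at 110–140 °C to the dienyl triflate F3; Pd(OAc)2/dppf/HCO2H/Et3N then removes the triflate and the route is rejoined at 22.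

Step 16. Protonation may occur at the wrong diene terminus, or the product alkene may be reduced further. Fallback: deliver the C5 hydrogen through a lactone instead of a cation. It sets out from 22: hydration of the nitrile with [PtH(PMe2OH)(PMe2O)2H] (EtOH–H2O, 80 °C) would give the primary amide F4. Iodolactonisation through the amide oxygen (I2, NaHCO3, THF–H2O; iodonium on the α-face, oxygen attack at C6 from the β-face, hydrolysis of the iminolactone) would give the iodolactone F5. Bu3SnH/AIBN would give the lactone F6, the C5 radical taking hydrogen from the open α-face. The zerovalent palladium catalyst Pd(PPh3)4 with NaBH4 would open the allylic lactone with hydride delivery to C6 to give the acid F7. LiAlH4 would give the alcohol F8, Bu4NF the diol F9, and MnO2 (allylic alcohol only) the hydroxy enal F10; Pinnick oxidation as in step 15 rejoins the route at 28.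

Step 18. Acylation of the hindered axial neopentyl alcohol may be slow, and the angeloyl group may isomerise from (Z) to (E) while it waits. Fallback: build the (Z)-alkene of the ester in place. It sets out from 28: Me3SiCHN2 in MeOH–toluene would give the methyl ester F11; DCC-mediated acylation with 2-[bis(2,2,2-trifluoroethoxy)phosphoryl]propanoic acid would give the phosphonate F12; Still–Gennari olefination (KN(SiMe3)2, 18-crown-6, THF, −78 °C, acetaldehyde) would give the angelate methyl ester F13; Me3SnOH (1,2-dichloroethane, 70 °C) should cleave only the unhindered methyl ester and the route is rejoined at 31.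

**Further compounds**

F1 | step 12 | (2R,6E,10Z)-12-(tert-butyldiphenylsilyloxy)-2-(4-hydroxy-3-methyl-2-oxo-2H-pyran-6-yl)-2,6,10-trimethyldodeca-6,10-dienenitrile | N#C[C@@](c1cc(O)c(C)c(=O)o1)(C)CCC/C(C)=C/CC/C(C)=C\CO[Si](c2ccccc2)(c2ccccc2)C(C)(C)C
F2 | step 12 | 4-trifluoromethanesulfonate of F1 | N#C[C@@](c1cc(OS(=O)(=O)C(F)(F)F)c(C)c(=O)o1)(C)CCC/C(C)=C/CC/C(C)=C\CO[Si](c2ccccc2)(c2ccccc2)C(C)(C)C
F3 | step 12 | analogue of 22 with a trifluoromethanesulfonyloxy group on the diene carbon next to the methyl-bearing carbon (C7 of the labdane skeleton) | N#C[C@@]1(C)CCC[C@]2(C)[C@@H](CC/C(C)=C\CO[Si](c3ccccc3)(c3ccccc3)C(C)(C)C)C(C)=C(OS(=O)(=O)C(F)(F)F)C=C12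
F4 | step 16 | primary carboxamide from the nitrile of 22 | NC(=O)[C@@]1(C)CCC[C@]2(C)[C@@H](CC/C(C)=C\CO[Si](c3ccccc3)(c3ccccc3)C(C)(C)C)C(C)=CC=C12
F5 | step 16 | 5α-iodo-19,6β-lactone (γ-lactone from the C19 carbonyl to the β-oxygen on C6, iodine on C5, C7=C8 alkene) | O=C4[C@@]1(C)CCC[C@]2(C)[C@@H](CC/C(C)=C\CO[Si](c3ccccc3)(c3ccccc3)C(C)(C)C)C(C)=C[C@@H](O4)[C@@]12I
F6 | step 16 | 19,6β-lactone with 5α-H | O=C4[C@@]1(C)CCC[C@]2(C)[C@@H](CC/C(C)=C\CO[Si](c3ccccc3)(c3ccccc3)C(C)(C)C)C(C)=C[C@@H](O4)[C@@H]12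
F7 | step 16 | 15-(tert-butyldiphenylsilyloxy)labda-7,13Z-dien-19-oic acid | OC(=O)[C@@]1(C)CCC[C@]2(C)[C@@H](CC/C(C)=C\CO[Si](c3ccccc3)(c3ccccc3)C(C)(C)C)C(C)=CC[C@@H]12
F8 | step 16 | 15-(tert-butyldiphenylsilyloxy)labda-7,13Z-dien-19-ol | OC[C@@]1(C)CCC[C@]2(C)[C@@H](CC/C(C)=C\CO[Si](c3ccccc3)(c3ccccc3)C(C)(C)C)C(C)=CC[C@@H]12
F9 | step 16 | labda-7,13Z-diene-15,19-diol | OC[C@@]1(C)CCC[C@]2(C)[C@@H](CC/C(C)=C\CO)C(C)=CC[C@@H]12
F10 | step 16 | 19-hydroxylabda-7,13Z-dien-15-al | OC[C@@]1(C)CCC[C@]2(C)[C@@H](CC/C(C)=C\C=O)C(C)=CC[C@@H]12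
F11 | step 18 | methyl ester of 28 | OC[C@@]1(C)CCC[C@]2(C)[C@@H](CC/C(C)=C\C(=O)OC)C(C)=CC[C@@H]12
F12 | step 18 | 2-[bis(2,2,2-trifluoroethoxy)phosphoryl]propanoate of F11 (both epimers at the phosphonate carbon) | CC(P(=O)(OCC(F)(F)F)OCC(F)(F)F)C(=O)OC[C@@]1(C)CCC[C@]2(C)[C@@H](CC/C(C)=C\C(=O)OC)C(C)=CC[C@@H]12
F13 | step 18 | methyl ester of 31 | C/C=C(/C)C(=O)OC[C@@]1(C)CCC[C@]2(C)[C@@H](CC/C(C)=C\C(=O)OC)C(C)=CC[C@@H]12
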